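**Plan**

- Retrosynthesis cuts, in order: the four O–benzyl bonds; C4–C4a of ring C (acyl carbon to ring A); O1–C2 (aryl vinyl ether); C2–C3 (a formyl carbon on an arylacetate); and on ring B the C5'–CMe2 bond and the ArCH2–CO2Me homologation.
- Enabling feature: the oxygens on C5, C7 and C8a of ring A are 1,3,5-related. A 3,5-bis(benzyloxy)phenoxy group on C2 is therefore symmetric, and the carbon that becomes C4a is ortho to O1 and ortho/para to the two benzyloxy groups.
- Forward: ring B is carried from 2,3-dihydroxy-4-methoxybenzaldehyde to the reverse-prenylated arylacetate, C2 is added as a formyl group, ring A is attached through O1, and ring C closes last by acylation at C4a. Global debenzylation ends the route.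
- Stereochemistry: the target has no stereocentre. The only stereochemical element on the way, the C2=C3 geometry, is adjusted in the flask during ring closure.

Key step: step 11

Remark: the addition–elimination of step 9 is assumed to give the acrylate mainly as the (E)-isomer (aryloxy trans to the ester), as for related 3-alkoxy-2-arylacrylates. Any (Z)-isomer is carried along, and the (Z)-geometry needed for closure is reached in the flask as acyl chloride 16.

Remark: compound 5 is racemic at sulfur and its alkene geometry is uncontrolled. Both elements disappear in step 4, so it is drawn without descriptors.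

Remark: steps 1 and 8 each install two benzyl groups, so benzyl bromide 2 is used in two equivalents there; the second equivalent is entered as a reagent that adds atoms.

**Route**

Step 1
Reactants: 1 2,3-dihydroxy-4-methoxybenzaldehyde; 2 benzyl bromide
Product: 3 2,3-bis(benzyloxy)-4-methoxybenzaldehyde
Conditions: BnBr (2.2 equiv), K2CO3, DMF, 60 °C
Reagents that add atoms: benzyl bromide (second equivalent of 2), BrCc1ccccc1
Why: Twofold Williamson etherification; both catechol hydroxyls, including the 2-OH chelated to the aldehyde, should be alkylated in warm DMF while the aldehyde and the methyl ether are untouched.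

Step 2
Reactants: 3 2,3-bis(benzyloxy)-4-methoxybenzaldehyde
Product: 4 2,3-bis(benzyloxy)-5-bromo-4-methoxybenzaldehyde
Conditions: NBS, DMF, rt
Reagents that add atoms: N-bromosuccinimide, O=C1CCC(=O)N1Br
Why: Electrophilic aromatic bromination; C5 is ortho to the methoxy group, para to the 2-benzyloxy group and meta to the aldehyde, whereas C6 is ortho to the deactivating aldehyde, so the 5-bromo isomer is expected, as is usual for 2,3,4-trialkoxybenzaldehydes.

Step 3
Reactants: 4 2,3-bis(benzyloxy)-5-bromo-4-methoxybenzaldehyde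
Product: 5 2,3-bis(benzyloxy)-5-bromo-4-methoxy-1-[2-(methylsulfanyl)-2-(methylsulfinyl)ethenyl]benzene
Conditions: CH3SCH2S(O)CH3 (FAMSO), benzyltrimethylammonium hydroxide (cat.), THF, reflux
Reagents that add atoms: methyl (methylsulfinyl)methyl sulfide, CSCS(C)=O
Why: Knoevenagel-type condensation of the aldehyde with the acidic methylene of FAMSO under hydroxide catalysis should give the ketene dithioacetal S-oxide, a masked arylacetic acid.

Step 4
Reactants: 5 2,3-bis(benzyloxy)-5-bromo-4-methoxy-1-[2-(methylsulfanyl)-2-(methylsulfinyl)ethenyl]benzene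
Product: 6 methyl 2-[2,3-bis(benzyloxy)-5-bromo-4-methoxyphenyl]acetate
Conditions: HCl, MeOH, rt → 50 °C
Reagents that add atoms: methanol, CO
Why: Acid-promoted methanolysis of the ketene dithioacetal S-oxide (protonation at the benzylic carbon, addition of methanol, Pummerer-type loss of the two sulfur groups) should give the one-carbon-homologated ester; it is run before the alkene exists, and the aryl benzyl ethers and aryl bromide tolerate methanolic HCl.

Step 5
Reactants: 6 methyl 2-[2,3-bis(benzyloxy)-5-bromo-4-methoxyphenyl]acetate; 7 prenylboronic acid pinacol ester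
Product: 8 methyl 2-[2,3-bis(benzyloxy)-4-methoxy-5-(2-methylbut-3-en-2-yl)phenyl]acetate
Conditions: Pd(OAc)2 (cat.), t-BuXPhos (2-di-tert-butylphosphino-2',4',6'-triisopropylbiphenyl, cat.), K3PO4 (aq), MeCN, 70 °C
Reagents that add atoms: none
Why: Ligand-controlled γ-selective Suzuki–Miyaura allyl–aryl coupling; SE2' transmetalation places palladium on the tertiary carbon, and the bulky di-tert-butylbiarylphosphine in coordinating acetonitrile should force reductive elimination before the allyl group slips to its primary terminus, giving the 2-methylbut-3-en-2-yl group; the coupling is placed at the ester stage because an aldehyde would be allylborated by 7.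

Step 6
Reactants: 8 methyl 2-[2,3-bis(benzyloxy)-4-methoxy-5-(2-methylbut-3-en-2-yl)phenyl]acetate
Product: 9 methyl (Z)-2-[2,3-bis(benzyloxy)-4-methoxy-5-(2-methylbut-3-en-2-yl)phenyl]-3-hydroxyprop-2-enoate (chelated enol form of the 2-formyl ester)
Conditions: HCO2Me, NaH, THF, 0 °C → rt; then dil. HCl
Reagents that add atoms: methyl formate, COC=O
Why: Crossed Claisen condensation of the ester enolate with non-enolisable methyl formate, driven by formation of the stabilised formyl ester enolate, adds the carbon that becomes C2; acidification should give the hydrogen-bonded enol.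

Step 7
Reactants: 9 methyl (Z)-2-[2,3-bis(benzyloxy)-4-methoxy-5-(2-methylbut-3-en-2-yl)phenyl]-3-hydroxyprop-2-enoate
Product: 10 methyl (E)-2-[2,3-bis(benzyloxy)-4-methoxy-5-(2-methylbut-3-en-2-yl)phenyl]-3-[(4-methylbenzenesulfonyl)oxy]prop-2-enoate
Conditions: TsCl, Et3N, N-methylimidazole (cat.), CH2Cl2, 0 °C
Reagents that add atoms: p-toluenesulfonyl chloride, Cc1ccc(cc1)S(Cl)(=O)=O
Why: O-Sulfonylation of the enol under amine base with N-methylimidazole catalysis turns the future C2 into the electrophilic carbon of a vinylogous sulfonic–carboxylic anhydride; the non-chelating conditions are expected to favour the (E)-tosylate, though the geometry has no consequence.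

Step 8
Reactants: 11 phloroglucinol; 2 benzyl bromide
Product: 12 3,5-bis(benzyloxy)phenol
Conditions: BnBr (2 equiv), K2CO3, DMF, rt
Reagents that add atoms: benzyl bromide (second equivalent of 2), BrCc1ccccc1
Why: Twofold Williamson etherification under statistical control; with two equivalents of benzyl bromide and a weak base in a polar aprotic solvent the symmetric diether should be the main O-alkylation product and is separable from the mono- and tribenzyl ethers.

Step 9
Reactants: 10 methyl (E)-2-[2,3-bis(benzyloxy)-4-methoxy-5-(2-methylbut-3-en-2-yl)phenyl]-3-[(4-methylbenzenesulfonyl)oxy]prop-2-enoate; 12 3,5-bis(benzyloxy)phenol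
Product: 13 methyl (E)-3-[3,5-bis(benzyloxy)phenoxy]-2-[2,3-bis(benzyloxy)-4-methoxy-5-(2-methylbut-3-en-2-yl)phenyl]prop-2-enoate
Conditions: Cs2CO3, MeCN, rt → 40 °C
Reagents that add atoms: none
Why: Nucleophilic vinylic substitution by addition–elimination; the phenoxide oxygen adds at the β-carbon of the acrylate and the ester enolate expels tosylate, forming O1–C2, with O-attack favoured on this hard electrophile in a polar aprotic solvent and the more stable (E)-isomer expected.

Step 10
Reactants: 13 methyl (E)-3-[3,5-bis(benzyloxy)phenoxy]-2-[2,3-bis(benzyloxy)-4-methoxy-5-(2-methylbut-3-en-2-yl)phenyl]prop-2-enoate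
Product: 14 (E)-3-[3,5-bis(benzyloxy)phenoxy]-2-[2,3-bis(benzyloxy)-4-methoxy-5-(2-methylbut-3-en-2-yl)phenyl]prop-2-enoic acid
Conditions: LiOH, THF/MeOH/H2O, rt; then dil. HCl
Reagents that add atoms: lithium hydroxide, [Li+].[OH-]
Why: Saponification (acyl substitution by hydroxide); attack at the ester carbonyl should outrun conjugate attack at the hindered, 2-aryl-substituted acrylate, and once the carboxylate has formed the aryloxy group can no longer be expelled.

Step 11
Reactants: 14 (E)-3-[3,5-bis(benzyloxy)phenoxy]-2-[2,3-bis(benzyloxy)-4-methoxy-5-(2-methylbut-3-en-2-yl)phenyl]prop-2-enoic acid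
Product: 17 5,7-bis(benzyloxy)-3-[2,3-bis(benzyloxy)-4-methoxy-5-(2-methylbut-3-en-2-yl)phenyl]-4H-chromen-4-one, via (E)-acyl chloride 15 (not isolated), via (Z)-acyl chloride 16 (not isolated)
Conditions: 1-chloro-N,N,2-trimethylprop-1-en-1-amine, CH2Cl2, 0 °C → rt; then SnCl4, CH2Cl2, −78 → −30 °C, high dilution
Reagents that add atoms: none
Why: The α-chloroenamine converts the acid into acyl chloride 15 without releasing acid, and SnCl4 then polarises or ionises it to a β-aryloxy-stabilised acyl cation whose oxocarbenium–ketene resonance form has single-bond character at C2–C3, so 15 and 16 interconvert and only 16, with the acyl group cis to O1, can reach ring A. The acyl carbon C4 attacks C4a through a six-membered Wheland intermediate and loss of the proton restores aromaticity; ring C thus closes in a 6-exo sense at the activated carbonyl by forming C4–C4a. This is an intramolecular Friedel–Crafts acylation, the known way from 3-aryloxyacrylic acids to chromones. C4a is ortho to O1, ortho to one benzyloxy group and para to the other, so closure should proceed at −78 to −30 °C, where the aryl benzyl ethers and the monosubstituted alkene should persist. Regioselectivity needs no control because the two carbons ortho to O1 are equivalent by the symmetry of the 3,5-bis(benzyloxy)phenoxy ring. No stereocentre is formed, and the alkene geometry is erased by the ring.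

Step 12
Reactants: 17 5,7-bis(benzyloxy)-3-[2,3-bis(benzyloxy)-4-methoxy-5-(2-methylbut-3-en-2-yl)phenyl]-4H-chromen-4-one
Product: 18 5,7-dihydroxy-3-[2,3-dihydroxy-4-methoxy-5-(2-methylbut-3-en-2-yl)phenyl]-4H-chromen-4-one
Conditions: BCl3 (excess), pentamethylbenzene, CH2Cl2, −78 °C; then H2O
Reagents that add atoms: none
Why: Lewis-acid debenzylation with a non-Lewis-basic cation scavenger; BCl3 activates each benzyloxy oxygen and the benzyl cation is captured by pentamethylbenzene, so the alkene and the electron-rich rings should not be benzylated, and at −78 °C the aryl methyl ether should remain.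

**Compound list**

1 | 2,3-dihydroxy-4-methoxybenzaldehyde | COc1ccc(C=O)c(O)c1O | starting material
2 | benzyl bromide | BrCc1ccccc1 | starting material
3 | 2,3-bis(benzyloxy)-4-methoxybenzaldehyde | COc1ccc(C=O)c(OCc2ccccc2)c1OCc1ccccc1 | intermediate
4 | 2,3-bis(benzyloxy)-5-bromo-4-methoxybenzaldehyde | COc1c(Br)cc(C=O)c(OCc2ccccc2)c1OCc1ccccc1 | intermediate
5 | 2,3-bis(benzyloxy)-5-bromo-4-methoxy-1-[2-(methylsulfanyl)-2-(methylsulfinyl)ethenyl]benzene (racemic at sulfur, geometry not fixed) | COc1c(Br)cc(C=C(SC)S(C)=O)c(OCc2ccccc2)c1OCc1ccccc1 | intermediate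
6 | methyl 2-[2,3-bis(benzyloxy)-5-bromo-4-methoxyphenyl]acetate | COC(=O)Cc1cc(Br)c(OC)c(OCc2ccccc2)c1OCc1ccccc1 | intermediate
7 | prenylboronic acid pinacol ester (4,4,5,5-tetramethyl-2-(3-methylbut-2-en-1-yl)-1,3,2-dioxaborolane) | CC(C)=CCB1OC(C)(C)C(C)(C)O1 | starting material
8 | methyl 2-[2,3-bis(benzyloxy)-4-methoxy-5-(2-methylbut-3-en-2-yl)phenyl]acetate | COC(=O)Cc1cc(C(C)(C)C=C)c(OC)c(OCc2ccccc2)c1OCc1ccccc1 | intermediate
9 | methyl (Z)-2-[2,3-bis(benzyloxy)-4-methoxy-5-(2-methylbut-3-en-2-yl)phenyl]-3-hydroxyprop-2-enoate | COC(=O)/C(=C\O)c1cc(C(C)(C)C=C)c(OC)c(OCc2ccccc2)c1OCc1ccccc1 | intermediate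
10 | methyl (E)-2-[2,3-bis(benzyloxy)-4-methoxy-5-(2-methylbut-3-en-2-yl)phenyl]-3-[(4-methylbenzenesulfonyl)oxy]prop-2-enoate | COC(=O)/C(=C/OS(=O)(=O)c1ccc(C)cc1)c1cc(C(C)(C)C=C)c(OC)c(OCc2ccccc2)c1OCc1ccccc1 | intermediate
11 | phloroglucinol | Oc1cc(O)cc(O)c1 | starting material
12 | 3,5-bis(benzyloxy)phenol | Oc1cc(OCc2ccccc2)cc(OCc2ccccc2)c1 | intermediate
13 | methyl (E)-3-[3,5-bis(benzyloxy)phenoxy]-2-[2,3-bis(benzyloxy)-4-methoxy-5-(2-methylbut-3-en-2-yl)phenyl]prop-2-enoate | COC(=O)/C(=C/Oc1cc(OCc2ccccc2)cc(OCc2ccccc2)c1)c1cc(C(C)(C)C=C)c(OC)c(OCc2ccccc2)c1OCc1ccccc1 | intermediate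
14 | (E)-3-[3,5-bis(benzyloxy)phenoxy]-2-[2,3-bis(benzyloxy)-4-methoxy-5-(2-methylbut-3-en-2-yl)phenyl]prop-2-enoic acid | OC(=O)/C(=C/Oc1cc(OCc2ccccc2)cc(OCc2ccccc2)c1)c1cc(C(C)(C)C=C)c(OC)c(OCc2ccccc2)c1OCc1ccccc1 | intermediate
15 | (E)-3-[3,5-bis(benzyloxy)phenoxy]-2-[2,3-bis(benzyloxy)-4-methoxy-5-(2-methylbut-3-en-2-yl)phenyl]prop-2-enoyl chloride | ClC(=O)/C(=C/Oc1cc(OCc2ccccc2)cc(OCc2ccccc2)c1)c1cc(C(C)(C)C=C)c(OC)c(OCc2ccccc2)c1OCc1ccccc1 | intermediate (not isolated)
16 | (Z)-3-[3,5-bis(benzyloxy)phenoxy]-2-[2,3-bis(benzyloxy)-4-methoxy-5-(2-methylbut-3-en-2-yl)phenyl]prop-2-enoyl chloride | ClC(=O)/C(=C\Oc1cc(OCc2ccccc2)cc(OCc2ccccc2)c1)c1cc(C(C)(C)C=C)c(OC)c(OCc2ccccc2)c1OCc1ccccc1 | intermediate (not isolated)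
17 | 5,7-bis(benzyloxy)-3-[2,3-bis(benzyloxy)-4-methoxy-5-(2-methylbut-3-en-2-yl)phenyl]-4H-chromen-4-one | C=CC(C)(C)c1cc(-c2coc3cc(OCc4ccccc4)cc(OCc4ccccc4)c3c2=O)c(OCc2ccccc2)c(OCc2ccccc2)c1OC | intermediate
18 | 5,7-dihydroxy-3-[2,3-dihydroxy-4-methoxy-5-(2-methylbut-3-en-2-yl)phenyl]-4H-chromen-4-one | C=CC(C)(C)c1cc(-c2coc3cc(O)cc(O)c3c2=O)c(O)c(O)c1OC | target

**Count**

Total steps: 12. Longest linear sequence: 11 steps (steps 1–7 and 9–12, from aldehyde 1); step 8 is a one-step side branch.

**Steps most likely to fail**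

Step 11. The E-to-Z equilibration of the activated acid may be slow. The acyl cation could then be captured by the neighbouring 2'-benzyloxy oxygen (lactonisation with loss of benzyl) or acylate a second molecule. Lewis-acid loss of benzyl groups or addition of HCl to the alkene may set in on warming.

The fallback sets out from ester 8 and phloroglucinol 11 and returns at chromone 17. It forms C4–C4a intermolecularly and then closes ring C at O1–C2 with a one-carbon unit.
- Ester 8 is saponified (LiOH, THF/H2O, then dil. HCl) to 2-[2,3-bis(benzyloxy)-4-methoxy-5-(2-methylbut-3-en-2-yl)phenyl]acetic acid F1.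
- Phloroglucinol 11 is perbenzylated with three equivalents of 2 (K2CO3, DMF) to 1,3,5-tris(benzyloxy)benzene F2.
- Trifluoroacetic anhydride in CH2Cl2 (0 °C → rt) joins F1 and F2 by Friedel–Crafts acylation to 2-[2,3-bis(benzyloxy)-4-methoxy-5-(2-methylbut-3-en-2-yl)phenyl]-1-[2,4,6-tris(benzyloxy)phenyl]ethan-1-one F3; the symmetry of the ring again removes any regiochemical question.
- One benzyl ether ortho to the ketone is removed by chelation-directed cleavage (BCl3, 1 equiv, CH2Cl2, −78 °C) to give 1-[2,4-bis(benzyloxy)-6-hydroxyphenyl]-2-[2,3-bis(benzyloxy)-4-methoxy-5-(2-methylbut-3-en-2-yl)phenyl]ethan-1-one F4.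
- N,N-Dimethylformamide dimethyl acetal (toluene, 80 °C) condenses at the methylene group, and the phenol closes onto the enaminone with loss of dimethylamine to give 17.

Step 5. The allyl group may slip on palladium before reductive elimination and deliver the linear prenyl isomer. Protodebromination, sluggish coupling at the bromide flanked by the methoxy group, or partial hydrolysis of the ester may also intervene.

The fallback sets out from bromide 6 and returns at 8 with the polarity reversed.
- Miyaura borylation (B2pin2, Pd(dppf)Cl2, KOAc, dioxane, 80 °C) gives methyl 2-[2,3-bis(benzyloxy)-4-methoxy-5-(4,4,5,5-tetramethyl-1,3,2-dioxaborolan-2-yl)phenyl]acetate F5.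
- Copper-catalysed SN2'-selective allylic substitution of prenyl diethyl phosphate (CuCl, 1,3-bis(2,6-diisopropylphenyl)imidazolium chloride, NaOMe, THF) then has the arylcopper species attack the disubstituted γ-carbon and expel phosphate. This builds the quaternary carbon and the terminal alkene of 8 without an allylpalladium intermediate.

Step 9. The phenoxide may attack sulfur instead of carbon (sulfonyl transfer, returning enol 9), or react through its ring carbons instead of oxygen.

The fallback sets out from enol 9 and returns at 13.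
- Oxalyl bromide with catalytic DMF in CH2Cl2 converts 9 into methyl (E)-2-[2,3-bis(benzyloxy)-4-methoxy-5-(2-methylbut-3-en-2-yl)phenyl]-3-bromoprop-2-enoate F6; either geometry would serve.
- An Ullmann-type C–O coupling with phenol 12 (CuI, N,N-dimethylglycine, Cs2CO3, dioxane, 90 °C) then forms O1–C2 at copper through the phenoxide oxygen. No sulfonyl group is present to divert the nucleophile.

Further compounds
F1 | step 11 | 2-[2,3-bis(benzyloxy)-4-methoxy-5-(2-methylbut-3-en-2-yl)phenyl]acetic acid | OC(=O)Cc1cc(C(C)(C)C=C)c(OC)c(OCc2ccccc2)c1OCc1ccccc1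
F2 | step 11 | 1,3,5-tris(benzyloxy)benzene | c1ccc(COc2cc(OCc3ccccc3)cc(OCc3ccccc3)c2)cc1
F3 | step 11 | 2-[2,3-bis(benzyloxy)-4-methoxy-5-(2-methylbut-3-en-2-yl)phenyl]-1-[2,4,6-tris(benzyloxy)phenyl]ethan-1-one | O=C(Cc1cc(C(C)(C)C=C)c(OC)c(OCc2ccccc2)c1OCc1ccccc1)c1c(OCc2ccccc2)cc(OCc2ccccc2)cc1OCc1ccccc1
F4 | step 11 | 1-[2,4-bis(benzyloxy)-6-hydroxyphenyl]-2-[2,3-bis(benzyloxy)-4-methoxy-5-(2-methylbut-3-en-2-yl)phenyl]ethan-1-one | O=C(Cc1cc(C(C)(C)C=C)c(OC)c(OCc2ccccc2)c1OCc1ccccc1)c1c(O)cc(OCc2ccccc2)cc1OCc1ccccc1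
F5 | step 5 | methyl 2-[2,3-bis(benzyloxy)-4-methoxy-5-(4,4,5,5-tetramethyl-1,3,2-dioxaborolan-2-yl)phenyl]acetate | COC(=O)Cc1cc(B2OC(C)(C)C(C)(C)O2)c(OC)c(OCc2ccccc2)c1OCc1ccccc1
F6 | step 9 | methyl (E)-2-[2,3-bis(benzyloxy)-4-methoxy-5-(2-methylbut-3-en-2-yl)phenyl]-3-bromoprop-2-enoate | COC(=O)/C(=C/Br)c1cc(C(C)(C)C=C)c(OC)c(OCc2ccccc2)c1OCc1ccccc1
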